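A small charge of reagent, 1.20 M against 1.0 M of solid substrate, is less than the two per substrate that a bis adduct takes, so I count that budget first.

- west: solid substrate 1 M; reagent 1.2 M; the very flask that is asked about, followed so far
- flask: solid substrate 1.0 M; reagent 1.20 M; time 2.5 d

west run (percent of the solid substrate charged)

| time / h | solid substrate / % | first product / % | other mono adduct / % |
|---|---|---|---|
| 3.00 | 60 | 2 | 3 |
| 6.00 | 41 | 0 | 2 |
| 10.0 | 35 | 0 | 0 |
| 12.0 | 33 | 1 | 4 |
| 15.0 | 31 | 0 | 2 |
| 20.0 | 33 | 0 | 0 |

(scatter of a reading: 1.5 percentage points)

- solid, in amounts per volume of the solution: solid substrate
- at the start none of the solid substrate is in solution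

- how much solid substrate there is at 2.5 d, in percent of the solid substrate charged (only what is still solid)
- how much first product there is at 2.5 d, in percent of the solid substrate charged
- how much other mono adduct there is at 2.5 d, in percent of the solid substrate charged
- how much bis adduct there is at 2.5 d, in percent of the solid substrate charged

The west run is this flask followed so far, and I draw its solid curve from both ends. At the start, the chord to the first reading loses a fraction 0.133 h⁻¹ of the charge. At the far end, the last three readings average 32.3%. The two lines cross at

t(knee) = (whole charge − level) / slope = 5.08 h

The reading of 41% at 6.00 h still stands higher than the level, so the knee is rounded. First product and other mono adduct read no higher than 2% and 4%, with a scatter of 1.5 percentage points, so I take bis adduct as the main destination.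

ceiling = c(reagent) / (two × c(solid substrate)) = 60.0%

This reagent ceiling is the bis adduct, in percent of the solid charged, that the limiting reagent pays for at two each. It leaves 40.0% of the charge outside bis adduct, but the solid levels 7.7 points lower, so that difference must stand in some other form. I commit to bis adduct just under the ceiling and to solid at the level.

The forecast gives solid substrate 32% (29% to 36%), first product 0.5%, other mono adduct 1.5% and bis adduct 59% (53% to 60%), and says: “The plateau therefore reflects reagent exhaustion plus saturation”.

This flask gives solid substrate 30.9%, first product 0.0429%, other mono adduct 2.41% and bis adduct 57.7%, each within the forecast's tolerance.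

    starting material + reagent → first product + by-product (k = 0.0451 M⁻¹ min⁻¹)
    starting material + reagent → other mono adduct + by-product (k = 0.0136 M⁻¹ min⁻¹)
    reagent + first product → bis adduct + by-product (k = 0.179 M⁻¹ min⁻¹)
    reagent + other mono adduct → bis adduct + by-product (k = 0.0255 M⁻¹ min⁻¹)
    starting material + first product → side product (k = 0.0268 M⁻¹ min⁻¹)
    solid substrate ⇌ starting material, rate k6*(cs6 - [starting material]) while solid is left; crystals form when [starting material] > cs6 (solubility = 46.0 mM, k = 0.865 min⁻¹)

With reagent at 0%, bis adduct in this flask stands 2.3 points under the ceiling. Beyond the solid and the three adducts asked about, 9 points of the charge remains, held as starting material 4.60% and side product 4.39%. The neighbour flask with 2.5 M of solid substrate has a ceiling of 24.0%, which leaves 76.0% outside bis adduct. With its reagent at 0%, that flask gives bis adduct 23.1% and solid substrate 72.4%.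

(The readings stem from a simulated flask from invented constants; the scatter is artificial.)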